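For the chemist taking over the bench: teal, amber and blue each hold starting material with catalyst, closed and stirred, at three temperatures.

| flask | starting material | catalyst | temperature | remark | time |
|---|---|---|---|---|---|
| birch | 0.27 M | 2 mM | 28 °C | run made earlier |  |
| ash | 0.60 M | 2 mM | 55 °C | run made earlier |  |
| teal | 0.40 M | 2.0 mM | 65 °C |  | 8.0 h |
| amber | 0.40 M | 2.0 mM | 15 °C |  | 8.0 h |
| blue | 0.40 M | 2.0 mM | 40 °C |  | 8.0 h |

| run | time / h | target / % | starting material / % |
|---|---|---|---|
| birch | 3.00 | 22.8 | 69.5 |
| birch | 10.0 | 22.6 | 65.1 |
| birch | 20.0 | 22.5 | 65.7 |
| birch | 25.0 | 21.5 | 65.4 |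
| birch | 40.0 | 21.7 | 64.9 |
| birch | 50.0 | 21.2 | 65.6 |
| ash | 1.00 | 11.6 | 72.7 |
| ash | 1.50 | 13.4 | 72.7 |
| ash | 3.00 | 12.1 | 71.0 |
| ash | 5.00 | 11.9 | 73.3 |
| ash | 8.00 | 10.7 | 72.0 |
| ash | 12.0 | 12.5 | 72.1 |

(standard deviation of a reading: 1 percentage point)

- what was read earlier has a scatter of 1 percentage point, one standard deviation

1. which flask leads in amount of target, in percent of the starting material charged ("all alike" within 1.5 percentage points) (teal / amber / blue / all alike)
2. how much target is there at the end, in percent of the starting material charged: teal
3. how much target is there at the end, in percent of the starting material charged: amber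
4. how much target is there at the end, in percent of the starting material charged: blue

Target in birch holds level from 10.0 h to 50.0 h, and in ash from 1.00 h, so the reading to carry is the plateau ratio of target to starting material (thermodynamic control). My own reckoning follows. The plateau ratio reads 0.335 in birch and 0.166 in ash.

The two runs differ in charge as well as in temperature; this reckoning sets the charge aside. Between them the ratio falls over 27.0 K, which gives a rise of 26.7 K, the halving span, the temperature rise that halves the plateau ratio.

The remainder of the charge, per starting material, reads 0.195 in birch and 0.217 in ash, so 0.206 is taken for the new flasks.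

target share = ratio / (one + ratio + remainder)

teal: ratio 0.128, target 9.60%
amber: ratio 0.470, target 28.0%
blue: ratio 0.246, target 16.9%

Amber lies below birch and teal above ash, so both numbers are extrapolations. The bath must not be touched: the reckoned ratio in amber is 3.67 times that in teal.

The forecast puts amber in the lead, with target at 10% in teal, 28% in amber and 17% in blue, and holds that “these are equilibrium plateaus and not kinetic limits”.

At 8.00 h the flasks give 11.0% in teal, 28.8% in amber and 17.2% in blue, so amber leads.

    target ⇌ isomer of the product (K = 0.800, k = 0.0513 /h, Ea = 97.0 kJ/mol, ΔH = 20.0 kJ/mol)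
    isomer of the product + catalyst ⇌ starting material + catalyst, rate k2*[catalyst]*[isomer of the product] forward; the back reaction follows from the equilibrium constant (k = 292 /M/h, Ea = 49.0 kJ/mol)
    starting material + catalyst ⇌ target + catalyst, rate k3*[starting material]*[catalyst] forward; the back reaction follows from the equilibrium constant (K = 0.250, k = 337 /M/h, Ea = 40.0 kJ/mol, ΔH = −18.0 kJ/mol)
    (constants at 40 °C)

Blue ends at a ratio of 0.250, against 0.246 reckoned, and the remainder there is the isomer of the product, 13.8%. The neighbouring flask is blue run at 55 °C, with charges and time held. Carried up 15.0 K from blue through the halving span of 26.7 K, the ratio becomes 0.169, and with the remainder of 0.206 target comes to 12.3%. At 8.00 h the neighbouring flask holds 13.1% target beside 72.0% starting material.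

All runs were generated by integration from invented constants; scatter was added.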